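**Retrosynthetic overview**
1. 19 ⇐ 18 (hydrogenolysis of seventeen benzyl ethers and three C–Br bonds) ⇐ 17 + 15 (gallate on the C2' hydroxyl).
2. 17 ⇐ 11 + 16 by the bond C6 (benzo ring A of the chroman)–C1' (diarylmethine of the ring-opened unit): invertive Friedel–Crafts opening of a cis-aryl oxirane.
3. Enabling feature: C1' is benzylic to pyrogallol ring E and vicinal to the oxygen-bearing C2', so C1'–C2'(O) is a latent aryl oxirane; C6 lies between O5 and O7 and para to O1 of ring A, the most nucleophilic free carbon once C8 carries bromine.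
4. 11 ⇐ Z-alkene 10 ⇐ alkyne 9 ⇐ acetylide 6 + aldehyde 3; 16 ⇐ 14 + 15 ⇐ 13 ⇐ (−)-epigallocatechin 12, which supplies rings A, B and C and both chroman stereocentres, while acid chloride 15 supplies rings D and G.
5. Ring order: no ring of the target is built; the only ring made is the oxirane (step 7), and it is opened again in step 11.

Key step: step 11

Remark (assumption): the SMILES is read as (2R,3R) in the chroman unit, the configuration of natural (−)-epigallocatechin, and (1'R,2'S) in the open-chain unit. Locants: C1' diarylmethine, C2' carbinol, C3' methylene. Rings: A benzo ring and C pyran ring of the chroman, B pyrogallol on C2, D galloyl on O3, E pyrogallol on C1', F phloroglucinol on C3', G galloyl on O2'. Compounds 1, 4, 12 and 15 are taken as purchasable.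

**Route**

Step 1
Reactants: 1 1,3,5-tris(benzyloxy)benzene
Product: 3 2,4,6-tris(benzyloxy)benzaldehyde, via aryl iminium dichlorophosphate 2 (not isolated)
Conditions: POCl3 (1.5 equiv), DMF, 0 → 60 °C; then H2O, rt
Reagents that add atoms: N,N-dimethylformamide CN(C)C=O (formyl carbon); water O (carbonyl oxygen)
Why: Vilsmeier–Haack formylation of a phloroglucinol triether, whose three equivalent free positions make the single aldehyde unambiguous.

Step 2
Reactants: 4 3,4,5-tris(benzyloxy)benzaldehyde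
Product: 5 1,2,3-tris(benzyloxy)-5-ethynylbenzene
Conditions: dimethyl (1-diazo-2-oxopropyl)phosphonate (1.3 equiv), K2CO3 (2 equiv), MeOH/THF, 0 °C → rt
Reagents that add atoms: dimethyl (1-diazo-2-oxopropyl)phosphonate CC(=O)C(=[N+]=[N-])P(=O)(OC)OC
Why: Seyferth–Gilbert homologation in the Ohira–Bestmann variant converts an aryl aldehyde into the terminal alkyne under mild base that benzyl ethers tolerate.

Step 3
Reactants: 5 1,2,3-tris(benzyloxy)-5-ethynylbenzene; 3 2,4,6-tris(benzyloxy)benzaldehyde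
Product: 7 rac-1-[2,4,6-tris(benzyloxy)phenyl]-3-[3,4,5-tris(benzyloxy)phenyl]prop-2-yn-1-ol, via lithium acetylide 6 (not isolated)
Conditions: n-BuLi (1.05 equiv), THF, −78 °C; then 3, −78 → 0 °C; then H2O
Reagents that add atoms: none
Why: 1,2-addition of a lithium acetylide to an aldehyde; the carbinol centre is left racemic on purpose because step 4 removes it.

Step 4
Reactants: 7 rac-propargylic alcohol
Product: 8 1,3,5-tris(benzyloxy)-2-{3-[3,4,5-tris(benzyloxy)phenyl]prop-2-yn-1-yl}benzene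
Conditions: Et3SiH (6 equiv), CF3CO2H (2 equiv), CH2Cl2, −40 → 0 °C
Reagents that add atoms: none
Why: ionic hydrogenation, in which acid ionises the carbinol to a cation stabilised by the 2,4,6-trioxygenated ring and the alkyne, and excess silane should deliver hydride to the benzylic carbon faster than ring F of a second molecule can add.

Step 5
Reactants: 8 1,3-diarylpropyne
Product: 9 1,3,5-tris(benzyloxy)-2,4-dibromo-6-{3-[3,4,5-tris(benzyloxy)phenyl]prop-2-yn-1-yl}benzene
Conditions: NBS (2.05 equiv), CH2Cl2, −20 → 0 °C, dark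
Reagents that add atoms: N-bromosuccinimide O=C1CCC(=O)N1Br
Why: electrophilic aromatic bromination should go to the two free positions of ring F, each activated by three oxygen donors, ahead of ring E and the alkyne; the bromines silence ring F as a nucleophile for step 11.

Step 6
Reactants: 9 dibromo-1,3-diarylpropyne
Product: 10 1,3,5-tris(benzyloxy)-2,4-dibromo-6-{(2Z)-3-[3,4,5-tris(benzyloxy)phenyl]prop-2-en-1-yl}benzene
Conditions: H2 (1 atm), Pd/CaCO3 poisoned with Pb(OAc)2, quinoline, EtOAc, rt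
Reagents that add atoms: none
Why: Lindlar-type syn semihydrogenation of the alkyne should give the Z-alkene while the poisoned catalyst leaves benzyl ethers and the hindered aryl bromides alone.

Step 7
Reactants: 10 Z-alkene
Product: 11 (2S,3R)-2-{[2,4,6-tris(benzyloxy)-3,5-dibromophenyl]methyl}-3-[3,4,5-tris(benzyloxy)phenyl]oxirane (cis)
Conditions: (R,R)-N,N'-bis(3,5-di-tert-butylsalicylidene)-1,2-cyclohexanediaminomanganese chloride (8 mol %), N-methylmorpholine N-oxide (5 equiv), mCPBA (2 equiv), CH2Cl2, −78 °C; filtration through Et3N-deactivated silica, used at once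
Reagents that add atoms: 3-chloroperoxybenzoic acid OOC(=O)c1cccc(Cl)c1
Why: Jacobsen–Katsuki epoxidation of a cis-disubstituted aryl alkene, in which the (R,R)-salen ligand is expected, by analogy with cis-β-methylstyrene, to deliver oxygen to the face that makes the benzylic carbon R and the neighbouring carbon S.

Step 8
Reactants: 12 (−)-epigallocatechin
Product: 13 (2R,3R)-5,7-bis(benzyloxy)-2-[3,4,5-tris(benzyloxy)phenyl]chroman-3-ol
Conditions: BnBr (5.5 equiv), K2CO3 (6 equiv), DMF, −10 °C → rt, argon, dark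
Reagents that add atoms: benzyl bromide BrCc1ccccc1
Why: Williamson etherification in which carbonate deprotonates the five phenols but not the secondary C3 alcohol, so benzylation should stop at the penta-aryl ether and leave the C2 and C3 centres untouched.

Step 9
Reactants: 13 penta-O-benzyl-epigallocatechin
Product: 14 (2R,3R)-5,7-bis(benzyloxy)-8-bromo-2-[3,4,5-tris(benzyloxy)phenyl]chroman-3-ol
Conditions: NBS (1.0 equiv), CH2Cl2, −78 → −20 °C
Reagents that add atoms: N-bromosuccinimide O=C1CCC(=O)N1Br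
Why: electrophilic bromination of 5,7-di-O-benzylflavan-3-ols with NBS is known to go to C8 rather than C6, which installs a removable blocking group and leaves C6 as the only free carbon of ring A.

Step 10
Reactants: 14 8-bromo-penta-O-benzyl-epigallocatechin; 15 3,4,5-tris(benzyloxy)benzoyl chloride
Product: 16 (2R,3R)-5,7-bis(benzyloxy)-8-bromo-2-[3,4,5-tris(benzyloxy)phenyl]chroman-3-yl 3,4,5-tris(benzyloxy)benzoate
Conditions: 15 (1.5 equiv), Et3N (3 equiv), DMAP (0.2 equiv), CH2Cl2, 0 °C → rt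
Reagents that add atoms: none
Why: DMAP-catalysed acylation of the only free hydroxyl by an acid chloride, the standard galloylation of benzylated flavan-3-ols; the C3–O bond is not broken, so the configuration is retained.

Step 11
Reactants: 11 cis-oxirane; 16 8-bromo-octa-O-benzyl-epigallocatechin gallate
Product: 17 (2R,3R)-5,7-bis(benzyloxy)-8-bromo-6-{(1R,2S)-3-[2,4,6-tris(benzyloxy)-3,5-dibromophenyl]-2-hydroxy-1-[3,4,5-tris(benzyloxy)phenyl]propyl}-2-[3,4,5-tris(benzyloxy)phenyl]chroman-3-yl 3,4,5-tris(benzyloxy)benzoate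
Conditions: BF3·OEt2 (0.3 equiv), 4 Å molecular sieves, CH2Cl2, −78 → −40 °C, 11 added slowly to 16 (2 equiv); Et3N quench
Reagents that add atoms: none
Why: BF3 binds the oxirane oxygen and C6 of ring A of 16 attacks the benzylic oxirane carbon from the rear in a loose, invertive SN2-type Friedel–Crafts alkylation, after which loss of the C6 proton rearomatises ring A and protonates the alkoxide; the closest known reaction type is the Lewis-acid-promoted stereospecific ring opening of enantioenriched aryl epoxides by electron-rich arenes and indoles, together with the C4-to-C6 coupling of 8-bromoflavan nucleophiles in proanthocyanidin synthesis. No ring is closed, and the oxirane is the only ring opened. The new stereocentre C1' is fixed as R by inversion at the R-configured benzylic oxirane carbon (the descriptor stays R only because the ranking of its substituents changes), C2' keeps its S configuration because its C–O bond is not touched, and any minor enantiomer of 11 would end as a separable diastereomer because 16 is a single enantiomer. Site selectivity on the nucleophile is secured by the bromine that blocks C8, leaving C6, flanked by O5 and O7 and para to O1, as the most electron-rich free carbon, and self-alkylation of the epoxide is prevented by the two bromines on ring F. Chemoselectivity for the oxirane over the benzylic C2–O1 ether of ring C rests on ring strain, which should let the oxirane react at −78 °C where the pyran ring is inert, and the ester on O3 keeps that oxygen from competing as a nucleophile. Slow addition of 11 to excess 16 keeps the activated epoxide dilute and so disfavours free-cation formation and hydride shift to the ketone.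

Step 12
Reactants: 17 coupled (1'R,2'S)-alcohol; 15 3,4,5-tris(benzyloxy)benzoyl chloride
Product: 18 2'-O-[3,4,5-tris(benzyloxy)benzoyl] ester of 17 (heptadeca-O-benzyl tribromide)
Conditions: 15 (3 equiv), Et3N (5 equiv), DMAP (1 equiv), CH2Cl2, 40 °C
Reagents that add atoms: none
Why: DMAP-catalysed acylation of the only free hydroxyl by an acid chloride, which does not break the C2'–O bond and so retains the S configuration.

Step 13
Reactants: 18 heptadeca-O-benzyl tribromide
Product: 19 target, (2R,3R)-5,7-dihydroxy-6-[(1R,2S)-2-(3,4,5-trihydroxybenzoyloxy)-1-(3,4,5-trihydroxyphenyl)-3-(2,4,6-trihydroxyphenyl)propyl]-2-(3,4,5-trihydroxyphenyl)chroman-3-yl 3,4,5-trihydroxybenzoate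
Conditions: H2 (1 atm), Pd(OH)2/C, Et3N (4 equiv), THF/MeOH 1:1, rt; filtration under argon
Reagents that add atoms: none
Why: hydrogenolysis of seventeen benzyl ethers with concurrent hydrodebromination of three aryl bromides (Et3N traps HBr), a deprotection precedented for benzylated 8-bromoflavans that should leave both esters, the pyran C2–O1 bond and all four stereocentres intact.

**Compound list**
1 | 1,3,5-tris(benzyloxy)benzene | c1(OCc2ccccc2)cc(OCc2ccccc2)cc(OCc2ccccc2)c1 | starting material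
2 | N-{[2,4,6-tris(benzyloxy)phenyl]methylidene}-N-methylmethanaminium dichlorophosphate | C[N+](C)=Cc1c(OCc2ccccc2)cc(OCc2ccccc2)cc1OCc1ccccc1.[O-]P(=O)(Cl)Cl | intermediate
3 | 2,4,6-tris(benzyloxy)benzaldehyde | O=Cc1c(OCc2ccccc2)cc(OCc2ccccc2)cc1OCc1ccccc1 | intermediate
4 | 3,4,5-tris(benzyloxy)benzaldehyde | O=Cc1cc(OCc2ccccc2)c(OCc2ccccc2)c(OCc2ccccc2)c1 | starting material
5 | 1,2,3-tris(benzyloxy)-5-ethynylbenzene | C#Cc1cc(OCc2ccccc2)c(OCc2ccccc2)c(OCc2ccccc2)c1 | intermediate
6 | lithium [3,4,5-tris(benzyloxy)phenyl]acetylide | [Li]C#Cc1cc(OCc2ccccc2)c(OCc2ccccc2)c(OCc2ccccc2)c1 | intermediate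
7 | rac-1-[2,4,6-tris(benzyloxy)phenyl]-3-[3,4,5-tris(benzyloxy)phenyl]prop-2-yn-1-ol (racemic, no defined centre) | OC(C#Cc1cc(OCc2ccccc2)c(OCc2ccccc2)c(OCc2ccccc2)c1)c1c(OCc2ccccc2)cc(OCc2ccccc2)cc1OCc1ccccc1 | intermediate
8 | 1,3,5-tris(benzyloxy)-2-{3-[3,4,5-tris(benzyloxy)phenyl]prop-2-yn-1-yl}benzene | C(C#Cc1cc(OCc2ccccc2)c(OCc2ccccc2)c(OCc2ccccc2)c1)c1c(OCc2ccccc2)cc(OCc2ccccc2)cc1OCc1ccccc1 | intermediate
9 | 1,3,5-tris(benzyloxy)-2,4-dibromo-6-{3-[3,4,5-tris(benzyloxy)phenyl]prop-2-yn-1-yl}benzene | C(C#Cc1cc(OCc2ccccc2)c(OCc2ccccc2)c(OCc2ccccc2)c1)c1c(OCc2ccccc2)c(Br)c(OCc2ccccc2)c(Br)c1OCc1ccccc1 | intermediate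
10 | 1,3,5-tris(benzyloxy)-2,4-dibromo-6-{(2Z)-3-[3,4,5-tris(benzyloxy)phenyl]prop-2-en-1-yl}benzene | C(/C=C\c1cc(OCc2ccccc2)c(OCc2ccccc2)c(OCc2ccccc2)c1)c1c(OCc2ccccc2)c(Br)c(OCc2ccccc2)c(Br)c1OCc1ccccc1 | intermediate
11 | (2S,3R)-2-{[2,4,6-tris(benzyloxy)-3,5-dibromophenyl]methyl}-3-[3,4,5-tris(benzyloxy)phenyl]oxirane (cis) | C([C@@H]1O[C@@H]1c1cc(OCc2ccccc2)c(OCc2ccccc2)c(OCc2ccccc2)c1)c1c(OCc2ccccc2)c(Br)c(OCc2ccccc2)c(Br)c1OCc1ccccc1 | intermediate
12 | (−)-epigallocatechin, (2R,3R) | O[C@@H]1Cc2c(O)cc(O)cc2O[C@@H]1c1cc(O)c(O)c(O)c1 | starting material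
13 | (2R,3R)-5,7-bis(benzyloxy)-2-[3,4,5-tris(benzyloxy)phenyl]chroman-3-ol | O[C@@H]1Cc2c(OCc3ccccc3)cc(OCc3ccccc3)cc2O[C@@H]1c1cc(OCc3ccccc3)c(OCc3ccccc3)c(OCc3ccccc3)c1 | intermediate
14 | (2R,3R)-5,7-bis(benzyloxy)-8-bromo-2-[3,4,5-tris(benzyloxy)phenyl]chroman-3-ol | O[C@@H]1Cc2c(OCc3ccccc3)cc(OCc3ccccc3)c(Br)c2O[C@@H]1c1cc(OCc3ccccc3)c(OCc3ccccc3)c(OCc3ccccc3)c1 | intermediate
15 | 3,4,5-tris(benzyloxy)benzoyl chloride | O=C(Cl)c1cc(OCc2ccccc2)c(OCc2ccccc2)c(OCc2ccccc2)c1 | starting material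
16 | (2R,3R)-5,7-bis(benzyloxy)-8-bromo-2-[3,4,5-tris(benzyloxy)phenyl]chroman-3-yl 3,4,5-tris(benzyloxy)benzoate | O=C(O[C@@H]1Cc2c(OCc3ccccc3)cc(OCc3ccccc3)c(Br)c2O[C@@H]1c1cc(OCc3ccccc3)c(OCc3ccccc3)c(OCc3ccccc3)c1)c1cc(OCc3ccccc3)c(OCc3ccccc3)c(OCc3ccccc3)c1 | intermediate
17 | (2R,3R)-5,7-bis(benzyloxy)-8-bromo-6-{(1R,2S)-3-[2,4,6-tris(benzyloxy)-3,5-dibromophenyl]-2-hydroxy-1-[3,4,5-tris(benzyloxy)phenyl]propyl}-2-[3,4,5-tris(benzyloxy)phenyl]chroman-3-yl 3,4,5-tris(benzyloxy)benzoate | O[C@@H](Cc1c(OCc3ccccc3)c(Br)c(OCc3ccccc3)c(Br)c1OCc3ccccc3)[C@H](c1cc(OCc3ccccc3)c(OCc3ccccc3)c(OCc3ccccc3)c1)c1c(OCc3ccccc3)c(Br)c2c(c1OCc3ccccc3)C[C@@H](OC(=O)c1cc(OCc3ccccc3)c(OCc3ccccc3)c(OCc3ccccc3)c1)[C@@H](c1cc(OCc3ccccc3)c(OCc3ccccc3)c(OCc3ccccc3)c1)O2 | intermediate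
18 | 2'-O-[3,4,5-tris(benzyloxy)benzoyl] ester of 17, (2R,3R,1'R,2'S) | O=C(O[C@@H](Cc1c(OCc3ccccc3)c(Br)c(OCc3ccccc3)c(Br)c1OCc3ccccc3)[C@H](c1cc(OCc3ccccc3)c(OCc3ccccc3)c(OCc3ccccc3)c1)c1c(OCc3ccccc3)c(Br)c2c(c1OCc3ccccc3)C[C@@H](OC(=O)c1cc(OCc3ccccc3)c(OCc3ccccc3)c(OCc3ccccc3)c1)[C@@H](c1cc(OCc3ccccc3)c(OCc3ccccc3)c(OCc3ccccc3)c1)O2)c1cc(OCc3ccccc3)c(OCc3ccccc3)c(OCc3ccccc3)c1 | intermediate
19 | (2R,3R)-5,7-dihydroxy-6-[(1R,2S)-2-(3,4,5-trihydroxybenzoyloxy)-1-(3,4,5-trihydroxyphenyl)-3-(2,4,6-trihydroxyphenyl)propyl]-2-(3,4,5-trihydroxyphenyl)chroman-3-yl 3,4,5-trihydroxybenzoate | O=C(O[C@@H](Cc1c(O)cc(O)cc1O)[C@H](c1cc(O)c(O)c(O)c1)c1c(O)cc2c(c1O)C[C@@H](OC(=O)c1cc(O)c(O)c(O)c1)[C@@H](c1cc(O)c(O)c(O)c1)O2)c1cc(O)c(O)c(O)c1 | target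

**Count**
Total steps: 13. Longest linear sequence: 9 steps (1, 3, 4, 5, 6, 7, 11, 12, 13, from compound 1).

**Steps most likely to fail**

Step 11 (key step). The risk is that the electron-rich ring E lets the epoxide ionise before rear-side attack. A free cation could then be captured anti to the boron-bound oxygen (loss of the invertive course at C1') or undergo hydride shift to the ketone. The fallback reverses the stereochemical plan so that an ionising and an invertive course converge, and C2' is corrected afterwards. It sets out from 10 and 16 and returns at 17. Alkene 10 would be isomerised (I2, 5 mol %, CH2Cl2, visible light) to the E-alkene F1. Shi epoxidation (D-fructose-derived ketone, KHSO5 as 2KHSO5·KHSO4·K2SO4, K2CO3 buffer, MeCN/dimethoxymethane/H2O, 0 °C) would give the trans-(2R,3R)-oxirane F2. Coupling with 16 under the step 11 conditions should give the C2'-epimeric (1'R,2'R)-alcohol F3, because both invertive opening and capture anti to the complexed oxygen lead to this isomer. Oxidation with Dess–Martin periodinane (NaHCO3, CH2Cl2, 0 °C) would give the ketone F4, which is handled cold and without base because its C1' hydrogen is acidic. Reduction with LiBH(s-Bu)3 (THF, −78 °C) under Felkin–Anh control, hydride anti to the di-ortho-substituted ring-A aryl group, should then give the 2'S alcohol 17.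

Step 7. The risks are rotation in a benzylic radical on the manganese-oxo pathway (cis-to-trans erosion), incomplete facial selectivity, and acid-triggered rearrangement of the labile epoxide on isolation. The fallback gives up asymmetric epoxidation and lets the enantiopure coupling partner do the resolution. It sets out from 10 and returns at 17. Dimethyldioxirane (acetone, −20 °C, concerted and stereospecific) would convert 10 into the racemic cis-oxirane, that is 11 together with the enantiomeric cis-oxirane F5, used crude. Step 11 with single-enantiomer 16 would then give 17 and the (1'S,2'R) diastereomer F6, which are separated by chromatography.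

Step 13. The risks are that bromide released on the catalyst slows debenzylation, leaving partly benzylated material, and that the free polyphenol oxidises during a long reaction. The fallback separates the two events and uses a non-reductive debenzylation. It sets out from 18 and returns at 19. Bu3SnH (4 equiv) with AIBN (toluene, 80 °C) would remove the three bromines by radical reduction to give the bromine-free heptadeca-O-benzyl ether F7. BCl3 with pentamethylbenzene as benzyl-cation scavenger (CH2Cl2, −78 °C) would then cleave the seventeen aryl benzyl ethers, leaving both gallate esters, to give 19.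

**Further compounds**
F1 | step 11 | 1,3,5-tris(benzyloxy)-2,4-dibromo-6-{(2E)-3-[3,4,5-tris(benzyloxy)phenyl]prop-2-en-1-yl}benzene | C(/C=C/c1cc(OCc2ccccc2)c(OCc2ccccc2)c(OCc2ccccc2)c1)c1c(OCc2ccccc2)c(Br)c(OCc2ccccc2)c(Br)c1OCc1ccccc1
F2 | step 11 | (2R,3R)-2-{[2,4,6-tris(benzyloxy)-3,5-dibromophenyl]methyl}-3-[3,4,5-tris(benzyloxy)phenyl]oxirane (trans) | C([C@H]1O[C@@H]1c1cc(OCc2ccccc2)c(OCc2ccccc2)c(OCc2ccccc2)c1)c1c(OCc2ccccc2)c(Br)c(OCc2ccccc2)c(Br)c1OCc1ccccc1
F3 | step 11 | (1'R,2'R)-epimer of 17 at C2' | O[C@H](Cc1c(OCc3ccccc3)c(Br)c(OCc3ccccc3)c(Br)c1OCc3ccccc3)[C@H](c1cc(OCc3ccccc3)c(OCc3ccccc3)c(OCc3ccccc3)c1)c1c(OCc3ccccc3)c(Br)c2c(c1OCc3ccccc3)C[C@@H](OC(=O)c1cc(OCc3ccccc3)c(OCc3ccccc3)c(OCc3ccccc3)c1)[C@@H](c1cc(OCc3ccccc3)c(OCc3ccccc3)c(OCc3ccccc3)c1)O2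
F4 | step 11 | (1'R)-2'-ketone derived from F3 | O=C(Cc1c(OCc3ccccc3)c(Br)c(OCc3ccccc3)c(Br)c1OCc3ccccc3)[C@H](c1cc(OCc3ccccc3)c(OCc3ccccc3)c(OCc3ccccc3)c1)c1c(OCc3ccccc3)c(Br)c2c(c1OCc3ccccc3)C[C@@H](OC(=O)c1cc(OCc3ccccc3)c(OCc3ccccc3)c(OCc3ccccc3)c1)[C@@H](c1cc(OCc3ccccc3)c(OCc3ccccc3)c(OCc3ccccc3)c1)O2
F5 | step 7 | (2R,3S)-2-{[2,4,6-tris(benzyloxy)-3,5-dibromophenyl]methyl}-3-[3,4,5-tris(benzyloxy)phenyl]oxirane (cis, enantiomer of 11) | C([C@H]1O[C@H]1c1cc(OCc2ccccc2)c(OCc2ccccc2)c(OCc2ccccc2)c1)c1c(OCc2ccccc2)c(Br)c(OCc2ccccc2)c(Br)c1OCc1ccccc1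
F6 | step 7 | (1'S,2'R)-diastereomer of 17 | O[C@H](Cc1c(OCc3ccccc3)c(Br)c(OCc3ccccc3)c(Br)c1OCc3ccccc3)[C@@H](c1cc(OCc3ccccc3)c(OCc3ccccc3)c(OCc3ccccc3)c1)c1c(OCc3ccccc3)c(Br)c2c(c1OCc3ccccc3)C[C@@H](OC(=O)c1cc(OCc3ccccc3)c(OCc3ccccc3)c(OCc3ccccc3)c1)[C@@H](c1cc(OCc3ccccc3)c(OCc3ccccc3)c(OCc3ccccc3)c1)O2
F7 | step 13 | bromine-free heptadeca-O-benzyl ether of 19 | O=C(O[C@@H](Cc1c(OCc3ccccc3)cc(OCc3ccccc3)cc1OCc3ccccc3)[C@H](c1cc(OCc3ccccc3)c(OCc3ccccc3)c(OCc3ccccc3)c1)c1c(OCc3ccccc3)cc2c(c1OCc3ccccc3)C[C@@H](OC(=O)c1cc(OCc3ccccc3)c(OCc3ccccc3)c(OCc3ccccc3)c1)[C@@H](c1cc(OCc3ccccc3)c(OCc3ccccc3)c(OCc3ccccc3)c1)O2)c1cc(OCc3ccccc3)c(OCc3ccccc3)c(OCc3ccccc3)c1
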